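The meeting opened on something the readings will not allow: a substrate that feels the partner. The analyst reported that at 0.500 min the birch run, with c(partner) = 0.033 M, held 27% of its substrate, while the cedar run, with 3.94 times that charge, held 29%. That is a gap of 2 percentage points against a scatter of 1.5 points per reading.

| flask | substrate | partner | remark | time |
|---|---|---|---|---|
| birch | 0.17 M | 0.033 M | run made earlier |  |
| ash | 0.17 M | 0.075 M | run made earlier |  |
| cedar | 0.17 M | 0.13 M | run made earlier |  |
| Thursday's | 0.17 M | 0.0400 M |  | 6.0 min |
| Friday's | 0.17 M | 0.0800 M |  | 6.0 min |
| Monday's | 0.17 M | 0.150 M |  | 6.0 min |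

| run | time / min | target / % | substrate / % |
|---|---|---|---|
| birch | 0.500 | 64 | 27 |
| birch | 1.50 | 89 | 2 |
| birch | 3.00 | 96 | 0 |
| birch | 4.00 | 96 | 5 |
| birch | 6.00 | 93 | 0 |
| ash | 1.33 | 87 | 3 |
| ash | 2.50 | 93 | 0 |
| ash | 4.00 | 94 | 0 |
| ash | 5.00 | 93 | 0 |
| ash | 6.00 | 92 | 0 |
| cedar | 0.500 | 64 | 29 |
| cedar | 0.833 | 78 | 12 |
| cedar | 1.50 | 91 | 0 |
| cedar | 3.00 | 95 | 0 |
| cedar | 6.00 | 95 | 0 |

(standard deviation of a reading: 1.5 percentage points)

- the numbers in the tables scatter with a standard deviation of 1.5 percentage points
- "hardly changes" means that all values lie within two and a half points (for a concentration: within two and a half percent of the largest)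

1. amount of target at the end, in percent of the substrate charged for Thursday's, Friday's, Monday's, in this order
2. how that number moves from the first to the last of them (falls, then rises / rises, then falls / hardly changes / falls all the way / rises all the way)

The analyst proposed to carry one quantity: the time in which the substrate halves, reckoned from those two readings as a first-order decay. She called it the substrate clock and put it at 0.272 min.

The plant chemist asked what the clock buys. She answered that the asked 6.0 min holds 22.1 such half-lives, so the substrate in Thursday's, Friday's and Monday's flasks should be used up well before the sampling.

He objected that Monday's c(partner) of 0.150 M lies above cedar's 0.13 M. She replied that this step, a factor of 1.15, is smaller than the span over which the clock had shown no movement.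

The height of the plateau remained. He pointed to the small fall in birch, from 96% to 93%, but cedar stayed at 95%, and the meeting took that fall as too near the scatter to build on. The 9 target readings from 2.50 min onward average 94.1%, and our own reckoning, as minuted, is that figure for the three flasks, with a row that hardly changes.

The forecast gave 93.8%, 93.5% and 94.8%, shape hardly changes, holding that “the differences between runs are barely significant and show no convincing trend”.

The flask gives 94.5%, 94.5% and 94.5%, and the shape is hardly changes.

    substrate ⇌ intermediate A (K = 0.227, k = 0.0120 /s)
    intermediate A → intermediate B (k = 0.0133 /s)
    substrate → target (k = 0.0411 /s)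
    partner + intermediate B → intermediate C (k = 0.113 /M/s)
    partner + intermediate C → intermediate D (k = 0.146 /M/s)
    intermediate D → side product (k = 0.0191 /s)
    partner ⇌ dormant form (K = 0.550, k = 0.211 /s)

In Thursday's flask the partner's step on intermediate B, which lies past the fork between target and intermediate A, has a half-life for intermediate B of 4.0 min at 0.285 min, which is 14.7 times the substrate clock of 0.272 min. In Monday's flask, 3.00 min is 11.0 clock periods; by then the substrate stands at 0.147% and the target at 94.3%, and the side product stands at 4.35% at 6.00 min against Thursday's 1.08%, while both flasks reach 5.54% by 60.0 min.

The numbers in the tables are calculated for substances that don't exist, noise included.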